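**Retrosynthetic overview**
1. No ring is made: the resorcinol ring is bought as its 5-bromo derivative and joined to the chain (aryl–C1 bond) by hydroboration/B-alkyl Suzuki coupling, without protecting groups.
2. The (Z)-C8=C9 alkene comes from syn semihydrogenation of a C8≡C9 alkyne in the last step.
3. The C7–C8 bond comes from alkylation of a terminal acetylide with a C7 ω-bromoalkene.
4. The terminal alkyne comes from an alkyne zipper on a propargylic alcohol, which moves the triple bond five positions without touching the carbinol.
5. The C-15 stereocentre and the C14–C15 bond come from an oxazaborolidine-catalysed enantioselective alkynylation of a C3 aldehyde with a C7 alkyne.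

Assumption: 5-bromobenzene-1,3-diol, 7-bromohept-1-ene, B-chlorocatecholborane and (R)-Me-CBS oxazaborolidine are taken as commercially available; the target stereocentre reads as (S) at C-15 (OH > C-14 chain > ethyl > H), numbering the chain from the ring.

**Step 1**
Reactants: 1 hept-1-yne; 2 propanal
Product: 6 (S)-dec-4-yn-3-ol, via lithium hept-1-ynide 3 (not isolated), via B-heptynyl catecholboronate 4 (not isolated), via catecholborate ester 5 (not isolated)
Conditions: 1 (1.2 equiv), n-BuLi, toluene, −78 °C; B-chlorocatecholborane, −78 → 0 °C, LiCl filtered off; (R)-Me-CBS oxazaborolidine (10 mol %), 2 added over 2 h, toluene, −78 → −40 °C; H2O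
Reagents that add atoms: none
Why: Proposed new method: oxazaborolidine-catalysed enantioselective alkynyl transfer from a B-alkynyl catecholboronate to an aldehyde, in which boronate 4 (inert toward 2 on its own at low temperature) binds the ring nitrogen of the catalyst as catecholborane does in a CBS reduction while propanal binds the ring boron anti to its ethyl group, so the nitrogen-activated alkynyl group passes through a six-membered transition state to the Re face and gives the (S) carbinol; the closest known reaction types are the CBS reduction of ketones with catecholborane and the oxazaborolidine-promoted addition of alkynyl(dialkyl)boranes to aldehydes.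

**Step 2**
Reactants: 6 (S)-dec-4-yn-3-ol
Product: 8 (S)-dec-9-yn-3-ol, via dipotassium alkoxide-acetylide 7 (not isolated)
Conditions: KH (4 equiv), H2N(CH2)3NH2, rt, 1 h; then 6, 0 °C → rt, 3 h; H2O
Reagents that add atoms: none
Why: Alkyne zipper reaction (isomerisation with potassium 3-aminopropylamide), in which the triple bond walks along the chain through propargyl/allenyl anion equilibria and is trapped as the terminal acetylide, while the alkoxide blocks deprotonation at C-3 so the stereocentre is kept.

**Step 3**
Reactants: 8 (S)-dec-9-yn-3-ol; 9 7-bromohept-1-ene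
Product: 11 (S)-heptadec-16-en-9-yn-3-ol, via dilithium alkoxide-acetylide 10 (not isolated)
Conditions: n-BuLi (2.1 equiv), THF/DMPU, −78 → 0 °C; then 9 (1.2 equiv), 0 °C → rt; H2O
Reagents that add atoms: none
Why: SN2 alkylation of an alkoxide-acetylide dianion, in which the sp carbanion is far more nucleophilic toward the primary bromide than the hindered secondary lithium alkoxide, so C-alkylation dominates and the stereocentre is not involved.

**Step 4**
Reactants: 11 (S)-heptadec-16-en-9-yn-3-ol; 12 5-bromobenzene-1,3-diol
Product: 14 5-[(15S)-15-hydroxyheptadec-8-yn-1-yl]benzene-1,3-diol, via bis(9-BBN) adduct 13 (not isolated)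
Conditions: 9-BBN (2.3 equiv), THF, 0 °C → rt; then 12 (1.1 equiv), Pd(OAc)2 (4 mol %), SPhos (8 mol %), K3PO4 (3 M aq., 6 equiv), THF, 60 °C
Reagents that add atoms: none
Why: Anti-Markovnikov hydroboration with 9-BBN is strongly selective for the terminal alkene over the internal alkyne (the extra equivalent ties up the hydroxyl as a borinate that is cleaved on work-up), and the B-alkyl Suzuki–Miyaura coupling with the electron-rich SPhos ligand tolerates the phenoxides formed from unprotected 12 in aqueous base.

**Step 5**
Reactants: 14 5-[(15S)-15-hydroxyheptadec-8-yn-1-yl]benzene-1,3-diol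
Product: 15 Hansfordiol G [5-[(8Z,15S)-15-hydroxyheptadec-8-en-1-yl]benzene-1,3-diol]
Conditions: H2 (1 atm), Pd/CaCO3 poisoned with Pb(OAc)2 (Lindlar catalyst), quinoline, EtOAc, rt, stopped at 1.0 equiv H2
Reagents that add atoms: none
Why: Lindlar semihydrogenation delivers one equivalent of H2 syn across the alkyne on poisoned palladium to give the (Z)-alkene, leaving the arene and the remote C-15 stereocentre untouched.

**Compound list**
1 | hept-1-yne | C#CCCCCC | starting material
2 | propanal | CCC=O | starting material
3 | lithium hept-1-yn-1-ide | [Li+].[C-]#CCCCCC | intermediate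
4 | 2-(hept-1-yn-1-yl)-1,3,2-benzodioxaborole | CCCCCC#CB1Oc2ccccc2O1 | intermediate
5 | 2-{[(3S)-dec-4-yn-3-yl]oxy}-1,3,2-benzodioxaborole | CC[C@H](OB1Oc2ccccc2O1)C#CCCCCC | intermediate
6 | (3S)-dec-4-yn-3-ol | CC[C@H](O)C#CCCCCC | intermediate
7 | dipotassium (3S)-3-oxidodec-9-yn-10-ide | CC[C@H]([O-])CCCCCC#[C-].[K+].[K+] | intermediate
8 | (3S)-dec-9-yn-3-ol | CC[C@H](O)CCCCCC#C | intermediate
9 | 7-bromohept-1-ene | C=CCCCCCBr | starting material
10 | dilithium (3S)-3-oxidodec-9-yn-10-ide | CC[C@H]([O-])CCCCCC#[C-].[Li+].[Li+] | intermediate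
11 | (3S)-heptadec-16-en-9-yn-3-ol | CC[C@H](O)CCCCCC#CCCCCCC=C | intermediate
12 | 5-bromobenzene-1,3-diol | Oc1cc(O)cc(Br)c1 | starting material
13 | 9-{(15S)-15-[(9-borabicyclo[3.3.1]nonan-9-yl)oxy]heptadec-8-yn-1-yl}-9-borabicyclo[3.3.1]nonane | CC[C@H](OB1C2CCCC1CCC2)CCCCCC#CCCCCCCCB1C2CCCC1CCC2 | intermediate
14 | 5-[(15S)-15-hydroxyheptadec-8-yn-1-yl]benzene-1,3-diol | CC[C@H](O)CCCCCC#CCCCCCCCc1cc(O)cc(O)c1 | intermediate
15 | Hansfordiol G, 5-[(8Z,15S)-15-hydroxyheptadec-8-en-1-yl]benzene-1,3-diol | CC[C@H](O)CCCCC/C=C\CCCCCCCc1cc(O)cc(O)c1 | target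

**Step count and risks**
Total step count: 5. Longest linear sequence: 5 (fully linear, no protecting groups).

The three steps most likely to fail:

Step 1, the proposed new alkynylation. The boronate may not turn over at low temperature, or the ee may be low; the ee should be checked on 6 or 8 as the Mosher ester. The fallback uses known chemistry and sets out from propanal 2. Chiral phosphoric acid catalysis with (R)-TRIP (5 mol %), allenylboronic acid pinacol ester and 4 Å molecular sieves in toluene at −20 °C gives (S)-hex-5-yn-3-ol F1. The facial sense is taken to be the same as for other aldehydes, and the descriptor is S because propargyl outranks ethyl. The dianion of F1 (n-BuLi 2.2 equiv, THF/DMPU) is alkylated with 1-bromobutane to give (S)-dec-5-yn-3-ol F2. The zipper conditions of step 2 applied to F2 move the triple bond to the chain end, and the route is rejoined at 8.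

Step 3, the dianion alkylation. The risks are O-alkylation and E2 elimination of 9. The fallback sets out from 8. TBSCl and imidazole in DMF give tert-butyl{[(3S)-dec-9-yn-3-yl]oxy}dimethylsilane F3. Its mono-lithium acetylide (n-BuLi 1.05 equiv, THF/DMPU) is alkylated with 9 to give tert-butyl{[(3S)-heptadec-16-en-9-yn-3-yl]oxy}dimethylsilane F4. TBAF in THF removes the silyl group, and the route is rejoined at 11.

Step 4, hydroboration and coupling with the unprotected bromoresorcinol. The risks are slow oxidative addition into the bis-phenoxide of 12 and partial hydroboration of the alkyne. The fallback sets out from 12. MOMCl and i-Pr2NEt in CH2Cl2 give 1-bromo-3,5-bis(methoxymethoxy)benzene F5. This is coupled with the 9-BBN adduct 13, made from 11 as before, using PdCl2(dppf) and K3PO4 in THF/DMF/H2O at 60 °C, to give (3S)-17-[3,5-bis(methoxymethoxy)phenyl]heptadec-9-yn-3-ol F6. HCl in MeOH at rt removes both acetals, and the route is rejoined at 14.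

**Further compounds**
F1 | step 1 | (3S)-hex-5-yn-3-ol | CC[C@H](O)CC#C
F2 | step 1 | (3S)-dec-5-yn-3-ol | CC[C@H](O)CC#CCCCC
F3 | step 3 | tert-butyl{[(3S)-dec-9-yn-3-yl]oxy}dimethylsilane | CC[C@H](O[Si](C)(C)C(C)(C)C)CCCCCC#C
F4 | step 3 | tert-butyl{[(3S)-heptadec-16-en-9-yn-3-yl]oxy}dimethylsilane | CC[C@H](O[Si](C)(C)C(C)(C)C)CCCCCC#CCCCCCC=C
F5 | step 4 | 1-bromo-3,5-bis(methoxymethoxy)benzene | COCOc1cc(Br)cc(OCOC)c1
F6 | step 4 | (3S)-17-[3,5-bis(methoxymethoxy)phenyl]heptadec-9-yn-3-ol | CC[C@H](O)CCCCCC#CCCCCCCCc1cc(OCOC)cc(OCOC)c1
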